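**Retrosynthetic overview**
1. 19 ⇒ 18 (CHO → CO2H) ⇒ 16. The C2–C3 bond comes from axial capture of a C3 peroxycarbenium ion by an acetaldehyde enol silane, which sets C3.
2. 16 ⇒ 14. The C6–ethyl bond comes from Et3Al capture of the tertiary C6 peroxycarbenium ion, trans to the C4 ethyl. This is the key step and sets the quaternary C6.
3. 14 ⇒ 12. The only ring, the 1,2-dioxane, is closed in one operation by stitching H2O2 across an acyclic γ-keto aldehyde. Both C–O bonds form together, with no hydroperoxide/enoate oxa-Michael and no alkene hydroperoxidation.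
4. 12 ⇒ 10 + 11. The C4–C5 bond comes from enantioselective photoredox/enamine α-alkylation of butanal. This sets C4, which then relays to C6 and C3.
5. 10 ⇒ 7 ⇒ 6 ⇒ 4 ⇒ 2 ⇒ 1. Cu-catalysed MeMgBr conjugate addition sets C8. It follows a Wittig reaction, a Johnson–Claisen 1,3-chirality transfer (C10 and the 11E alkene) and a catalytic Et2Zn addition.

Assumption: acid numbering C1 (CO2H) to C14 is used throughout (target = 3S,4S,6R,8S,10R,11E), and the catalyst/ligand antipodes named in steps 1, 5 and 7 follow the accepted facial models; each exists in both mirror-image forms, so the antipode is taken if an induction runs the other way.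

**Step 1**
Reactants: 1 (E)-pent-2-enal
Product: 2 (3R,4E)-hept-4-en-3-ol
Conditions: Et2Zn (1.5 equiv), (+)-MIB (4 mol %), hexane/toluene, 0 °C; aq NH4Cl
Reagents that add atoms: diethylzinc, CC[Zn]CC
Why: This is a ligand-accelerated catalytic enantioselective dialkylzinc 1,2-addition in which the amino-alkoxide zinc complex delivers ethyl to the Re face of the enal carbonyl and gives the R carbinol without 1,4-addition.

**Step 2**
Reactants: 2 (3R,4E)-hept-4-en-3-ol
Product: 4 ethyl (3R,4E)-3-ethylhept-4-enoate, via mixed ketene acetal 3 (not isolated)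
Conditions: MeC(OEt)3 (5 equiv), EtCO2H (5 mol %), 138 °C, EtOH distilled off
Reagents that add atoms: triethyl orthoacetate, CC(OCC)(OCC)OCC
Why: In this Johnson–Claisen rearrangement the chair transition state keeps the carbinol ethyl equatorial, so it gives the E alkene (C11=C12) and moves chirality suprafacially from the C–O carbon to C10 (R to R).

**Step 3**
Reactants: 4 ethyl (3R,4E)-3-ethylhept-4-enoate
Product: 5 (3R,4E)-3-ethylhept-4-enal
Conditions: DIBAL-H (1.05 equiv), CH2Cl2, −78 °C; Rochelle salt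
Reagents that add atoms: none
Why: DIBAL-H partial ester reduction stops at the aldehyde because the tetrahedral aluminium hemiacetal survives at −78 °C, and the β-stereocentre and the isolated alkene are not touched.

**Step 4**
Reactants: 5 (3R,4E)-3-ethylhept-4-enal
Product: 6 (3E,6R,7E)-6-ethyldeca-3,7-dien-2-one
Conditions: Ph3P=CHC(O)CH3 (1.2 equiv), CH2Cl2, reflux
Reagents that add atoms: 1-(triphenyl-λ5-phosphanylidene)propan-2-one, CC(=O)C=P(c1ccccc1)(c1ccccc1)c1ccccc1
Why: A Wittig olefination with a stabilised ylide gives the E enone, and the aldehyde has no α-stereocentre to lose.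

**Step 5**
Reactants: 6 (3E,6R,7E)-6-ethyldeca-3,7-dien-2-one
Product: 7 (4S,6R,7E)-6-ethyl-4-methyldec-7-en-2-one
Conditions: MeMgBr (1.2 equiv), CuBr·SMe2 (5 mol %), (S,Rp)-Josiphos (PPh2/PCy2, 6 mol %), t-BuOMe, −75 °C; aq NH4Cl
Reagents that add atoms: methylmagnesium bromide, C[Mg]Br
Why: In this copper-catalysed asymmetric conjugate addition of a Grignard reagent to a linear enone the ligand controls delivery of methyl to the Si face of C8 (8S, syn to the C10 ethyl), and the isolated alkene is inert.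

**Step 6**
Reactants: 7 (4S,6R,7E)-6-ethyl-4-methyldec-7-en-2-one
Product: 10 (4S,6R,7E)-1-bromo-6-ethyl-4-methyldec-7-en-2-one, via kinetic lithium enolate 8 (not isolated), via trimethylsilyl enol ether 9 (not isolated)
Conditions: LDA (1.1 equiv), THF, −78 °C; TMSCl; cold NaHCO3 wash, crude; NBS (1.05 equiv), THF, −78 to 0 °C
Reagents that add atoms: N-bromosuccinimide, O=C1CCC(=O)N1Br
Why: Kinetic deprotonation at the methyl group followed by electrophilic bromination of the silyl enol ether works because the enol ether reacts with NBS far faster than the hindered 1,2-disubstituted alkene, and no stereocentre is involved.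

**Step 7**
Reactants: 10 (4S,6R,7E)-1-bromo-6-ethyl-4-methyldec-7-en-2-one, 11 butanal
Product: 12 (2S,6S,8R,9E)-2,8-diethyl-6-methyl-4-oxododec-9-enal
Conditions: 11 (2.5 equiv), (2S,5R)-2-tert-butyl-3,5-dimethylimidazolidin-4-one·HOTf (20 mol %), Ru(bpy)3Cl2 (0.5 mol %), 2,6-lutidine (2 equiv), DMF, visible light, 23 °C
Reagents that add atoms: none
Why: In this dual photoredox/enamine organocatalytic α-alkylation of an aldehyde the electrophilic α-acyl radical from 10 adds to the E-enamine face not shielded by the catalyst C5 methyl, which sets C4 as S, and 7-exo cyclisation onto the remote alkene is too slow to compete.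

**Step 8**
Reactants: 12 (2S,6S,8R,9E)-2,8-diethyl-6-methyl-4-oxododec-9-enal
Product: 14 (4S)-4-ethyl-6-[(2S,4R,5E)-4-ethyl-2-methyloct-5-en-1-yl]-3,6-dimethoxy-1,2-dioxane (C3/C6 anomer mixture), via dioxanediol 13 (not isolated)
Conditions: urea·H2O2 (1.5 equiv), Sc(OTf)3 (10 mol %), MeOH/CH2Cl2 1:3, 0 °C to rt
Reagents that add atoms: hydrogen peroxide (as urea adduct), OO; methanol, CO
Why: In this acid-catalysed double peroxyacetalisation H2O2, whose carbonyl adducts are much more favoured than those of water or methanol, bridges the 1,4-dicarbonyl as the six-membered bis-hemiperketal 13, and both anomeric OH groups are then exchanged for OMe; the known reaction types are 1,4-diketone to 1,2-dioxane-3,6-diol and ketone to α-methoxy hydroperoxide; C3 and C6 form as inconsequential anomers that are ionised later, and C4 survives because acetalisation outruns enolisation.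

**Step 9**
Reactants: 14 (4S)-4-ethyl-6-[(2S,4R,5E)-4-ethyl-2-methyloct-5-en-1-yl]-3,6-dimethoxy-1,2-dioxane
Product: 16 (4S,6R)-4,6-diethyl-6-[(2S,4R,5E)-4-ethyl-2-methyloct-5-en-1-yl]-3-methoxy-1,2-dioxane (C3 anomer mixture), via C6 peroxycarbenium triflate 15 (not isolated)
Conditions: Et3Al (3 equiv), then TMSOTf (1.1 equiv), CH2Cl2, −78 °C; Rochelle salt
Reagents that add atoms: triethylaluminium, CC[Al](CC)CC
Why: Proposed new method: TMSOTf ionises the ketal-type C6–OMe much faster than the acetal-type C3–OMe (tertiary versus secondary peroxycarbenium ion), and Et3Al, which leaves dialkyl peroxides alone at −78 °C, transfers ethyl to cation 15 along the axial trajectory of the half-chair that keeps the C4 ethyl pseudo-equatorial, that is trans to C4-Et (a top-face C3-OMe can only reinforce this by bridging), so the quaternary centre is set as 6R by the face of attack and not by telling an ethyl from the long chain; the closest known reaction types are Lewis-acid substitution of cyclic peroxyketals by allylsilanes or silyl ketene acetals and trialkylaluminium alkylation of tertiary oxocarbenium ions (C-glycosidation type), and the risks are β-hydride transfer from Et3Al and endocyclic C–O cleavage.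

**Step 10**
Reactants: 16 (4S,6R)-4,6-diethyl-6-[(2S,4R,5E)-4-ethyl-2-methyloct-5-en-1-yl]-3-methoxy-1,2-dioxane
Product: 18 2-[(3S,4S,6R)-4,6-diethyl-6-[(2S,4R,5E)-4-ethyl-2-methyloct-5-en-1-yl]-1,2-dioxan-3-yl]acetaldehyde, via C3 peroxycarbenium triflate 17 (not isolated)
Conditions: CH2=CHOSiMe3 (2 equiv), TMSOTf (20 mol %), CH2Cl2, −78 °C; pH 7 buffer
Reagents that add atoms: trimethyl(vinyloxy)silane, C=CO[Si](C)(C)C
Why: This is a Mukaiyama-type substitution of a cyclic peroxyacetal by a silyl enol ether, in which the ring is locked because a flip would place the C4 ethyl and the C6 chain 1,3-diaxial, so the stereoelectronically preferred axial attack, anti to the pseudo-axial C4–H, puts the new arm cis to the C4 ethyl (3S); a moderately reactive enol silane keeps the facial selectivity, and TMSOTf at −78 °C activates acetals but not the product aldehyde.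

**Step 11**
Reactants: 18 2-[(3S,4S,6R)-4,6-diethyl-6-[(2S,4R,5E)-4-ethyl-2-methyloct-5-en-1-yl]-1,2-dioxan-3-yl]acetaldehyde
Product: 19 2-[(3S,4S,6R)-4,6-diethyl-6-[(2S,4R,5E)-4-ethyl-2-methyloct-5-en-1-yl]-1,2-dioxan-3-yl]acetic acid
Conditions: NaClO2 (2 equiv), NaH2PO4, 2-methylbut-2-ene (10 equiv), t-BuOH/H2O, 0 °C to rt
Reagents that add atoms: sodium chlorite, [Na+].[O-]Cl=O
Why: The Pinnick oxidation runs at about pH 4, where the dialkyl peroxide is inert and base-induced loss of the β-peroxide or C3 epimerisation is avoided, the scavenger removes HOCl so the C11=C12 alkene survives, and no stereocentre is touched.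

**Compound list**
1 | (E)-pent-2-enal | CC/C=C/C=O | starting material
2 | (3R,4E)-hept-4-en-3-ol | CC[C@@H](O)/C=C/CC | intermediate
3 | (3R,4E)-3-[(1-ethoxyethenyl)oxy]hept-4-ene (mixed ketene acetal, not isolated) | CC[C@@H](OC(=C)OCC)/C=C/CC | intermediate
4 | ethyl (3R,4E)-3-ethylhept-4-enoate | CC/C=C/[C@H](CC)CC(=O)OCC | intermediate
5 | (3R,4E)-3-ethylhept-4-enal | CC/C=C/[C@H](CC)CC=O | intermediate
6 | (3E,6R,7E)-6-ethyldeca-3,7-dien-2-one | CC/C=C/[C@H](CC)C/C=C/C(C)=O | intermediate
7 | (4S,6R,7E)-6-ethyl-4-methyldec-7-en-2-one | CC/C=C/[C@H](CC)C[C@H](C)CC(C)=O | intermediate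
8 | lithium (4S,6R,7E)-6-ethyl-4-methyldeca-1,7-dien-2-olate (not isolated) | CC/C=C/[C@H](CC)C[C@H](C)CC(=C)[O-].[Li+] | intermediate
9 | {[(4S,6R,7E)-6-ethyl-4-methyldeca-1,7-dien-2-yl]oxy}trimethylsilane (not isolated) | CC/C=C/[C@H](CC)C[C@H](C)CC(=C)O[Si](C)(C)C | intermediate
10 | (4S,6R,7E)-1-bromo-6-ethyl-4-methyldec-7-en-2-one | CC/C=C/[C@H](CC)C[C@H](C)CC(=O)CBr | intermediate
11 | butanal | CCCC=O | starting material
12 | (2S,6S,8R,9E)-2,8-diethyl-6-methyl-4-oxododec-9-enal | CC/C=C/[C@H](CC)C[C@H](C)CC(=O)C[C@H](CC)C=O | intermediate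
13 | (4S)-4-ethyl-6-[(2S,4R,5E)-4-ethyl-2-methyloct-5-en-1-yl]-1,2-dioxane-3,6-diol (anomers, not isolated) | CC/C=C/[C@H](CC)C[C@H](C)CC1(O)C[C@H](CC)C(O)OO1 | intermediate
14 | (4S)-4-ethyl-6-[(2S,4R,5E)-4-ethyl-2-methyloct-5-en-1-yl]-3,6-dimethoxy-1,2-dioxane (C3/C6 anomers) | CC/C=C/[C@H](CC)C[C@H](C)CC1(OC)C[C@H](CC)C(OC)OO1 | intermediate
15 | C6 peroxycarbenium triflate (O1=C6 cation of 14 after loss of the C6 methoxide, not isolated) | CC/C=C/[C@H](CC)C[C@H](C)CC1C[C@H](CC)C(OC)O[O+]=1.[O-]S(=O)(=O)C(F)(F)F | intermediate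
16 | (4S,6R)-4,6-diethyl-6-[(2S,4R,5E)-4-ethyl-2-methyloct-5-en-1-yl]-3-methoxy-1,2-dioxane (C3 anomers) | CC/C=C/[C@H](CC)C[C@H](C)C[C@]1(CC)C[C@H](CC)C(OC)OO1 | intermediate
17 | C3 peroxycarbenium triflate (O2=C3 cation of 16 after loss of methoxide, not isolated) | CC/C=C/[C@H](CC)C[C@H](C)C[C@]1(CC)C[C@H](CC)C=[O+]O1.[O-]S(=O)(=O)C(F)(F)F | intermediate
18 | 2-[(3S,4S,6R)-4,6-diethyl-6-[(2S,4R,5E)-4-ethyl-2-methyloct-5-en-1-yl]-1,2-dioxan-3-yl]acetaldehyde | CC/C=C/[C@H](CC)C[C@H](C)C[C@]1(CC)C[C@H](CC)[C@H](CC=O)OO1 | intermediate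
19 | 2-[(3S,4S,6R)-4,6-diethyl-6-[(2S,4R,5E)-4-ethyl-2-methyloct-5-en-1-yl]-1,2-dioxan-3-yl]acetic acid | CC/C=C/[C@H](CC)C[C@H](C)C[C@]1(CC)C[C@H](CC)[C@H](CC(=O)O)OO1 | target

**Step count.** Total step count is 11. The longest linear sequence is 11 steps (1 to 19). No protecting groups are used.

**Steps most likely to fail**

**Step 9 (ethyl transfer to the C6 peroxycarbenium ion).** Et3Al may reduce the cation by β-hydride transfer, attack the O–O bond, or capture the ring-opened methoxycarbenium ion.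
- The fallback sets out from 14 and comes back at 16. It replaces the organometallic by a two-carbon π-nucleophile of proven compatibility and then removes the oxygen.
- Trimethyl(vinyloxy)silane with catalytic TMSOTf (CH2Cl2, −78 °C) reacts at the C6 ketal from the same face. It gives 2-{(3R,5S)-5-ethyl-3-[(2S,4R,5E)-4-ethyl-2-methyloct-5-en-1-yl]-6-methoxy-1,2-dioxan-3-yl}acetaldehyde F3.
- NaBH4 in MeOH at 0 °C gives 2-{(3R,5S)-5-ethyl-3-[(2S,4R,5E)-4-ethyl-2-methyloct-5-en-1-yl]-6-methoxy-1,2-dioxan-3-yl}ethan-1-ol F4.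
- Premixed I2/PPh3/imidazole at 0 °C gives (3R,5S)-5-ethyl-3-[(2S,4R,5E)-4-ethyl-2-methyloct-5-en-1-yl]-3-(2-iodoethyl)-6-methoxy-1,2-dioxane F5.
- NaBH4 in DMSO at rt reduces the primary iodide to the ethyl group of 16.

**Step 8 (one-pot ring assembly).** The keto aldehyde may divert to 2,5-dimethoxytetrahydrofurans, a furan, or bis-hydroperoxides.
- The fallback sets out from 12 and comes back at 14. It gives up the self-assembly and makes the two C–O bonds one after the other from a differentiated precursor.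
- Chemoselective acetalisation of the aldehyde (MeOH, PPTS, 3 Å sieves, 0 °C) gives (2S,6S,8R,9E)-2,8-diethyl-1,1-dimethoxy-6-methyldodec-9-en-4-one F1.
- Perhydrolysis of the ketone alone (urea·H2O2, Sc(OTf)3, MeOH) gives the isolable (2S,6S,8R,9E)-2,8-diethyl-4-hydroperoxy-1,1,4-trimethoxy-6-methyldodec-9-ene F2.
- Water-free trans-acetalisation (PPTS, benzene, 4 Å sieves to take up MeOH) closes the hydroperoxide onto the acetal carbon and gives 14.

**Step 10 (3,4-cis selectivity and lability of the β-peroxy aldehyde).** The equatorial C4 ethyl may push the enol silane to the other face.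
- The fallback sets out from 16 and comes back at 18. It uses the slimmest possible carbon nucleophile, for which axial attack is least perturbed, and turns it into the CH2CHO arm afterwards.
- Me2AlC≡CSiMe3 with BF3·OEt2 (CH2Cl2, −78 °C) gives {[(3R,4S,6R)-4,6-diethyl-6-[(2S,4R,5E)-4-ethyl-2-methyloct-5-en-1-yl]-1,2-dioxan-3-yl]ethynyl}trimethylsilane F6.
- Buffered TBAF/AcOH (THF, 0 °C) gives (3R,4S,6R)-4,6-diethyl-6-[(2S,4R,5E)-4-ethyl-2-methyloct-5-en-1-yl]-3-ethynyl-1,2-dioxane F7.
- Anti-Markovnikov hydration by Cy2BH (1.05 equiv, 0 °C; the terminal alkyne reacts before the hindered internal alkene) and NaBO3 oxidation gives 18.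

**Further compounds**
F1 | step 8 | (2S,6S,8R,9E)-2,8-diethyl-1,1-dimethoxy-6-methyldodec-9-en-4-one | CC/C=C/[C@H](CC)C[C@H](C)CC(=O)C[C@H](CC)C(OC)OC
F2 | step 8 | (2S,6S,8R,9E)-2,8-diethyl-4-hydroperoxy-1,1,4-trimethoxy-6-methyldodec-9-ene | CC/C=C/[C@H](CC)C[C@H](C)CC(OC)(OO)C[C@H](CC)C(OC)OC
F3 | step 9 | 2-{(3R,5S)-5-ethyl-3-[(2S,4R,5E)-4-ethyl-2-methyloct-5-en-1-yl]-6-methoxy-1,2-dioxan-3-yl}acetaldehyde | CC/C=C/[C@H](CC)C[C@H](C)C[C@]1(CC=O)C[C@H](CC)C(OC)OO1
F4 | step 9 | 2-{(3R,5S)-5-ethyl-3-[(2S,4R,5E)-4-ethyl-2-methyloct-5-en-1-yl]-6-methoxy-1,2-dioxan-3-yl}ethan-1-ol | CC/C=C/[C@H](CC)C[C@H](C)C[C@]1(CCO)C[C@H](CC)C(OC)OO1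
F5 | step 9 | (3R,5S)-5-ethyl-3-[(2S,4R,5E)-4-ethyl-2-methyloct-5-en-1-yl]-3-(2-iodoethyl)-6-methoxy-1,2-dioxane | CC/C=C/[C@H](CC)C[C@H](C)C[C@]1(CCI)C[C@H](CC)C(OC)OO1
F6 | step 10 | {[(3R,4S,6R)-4,6-diethyl-6-[(2S,4R,5E)-4-ethyl-2-methyloct-5-en-1-yl]-1,2-dioxan-3-yl]ethynyl}trimethylsilane | CC/C=C/[C@H](CC)C[C@H](C)C[C@]1(CC)C[C@H](CC)[C@H](C#C[Si](C)(C)C)OO1
F7 | step 10 | (3R,4S,6R)-4,6-diethyl-6-[(2S,4R,5E)-4-ethyl-2-methyloct-5-en-1-yl]-3-ethynyl-1,2-dioxane | CC/C=C/[C@H](CC)C[C@H](C)C[C@]1(CC)C[C@H](CC)[C@H](C#C)OO1
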